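**Plan**
- Retrosynthetic cuts: the O8 and O9 ester bonds and C11=C13; then C4=C5, traced back to a C4–SO2–C5 bridge, so that the nine-membered oxacycle (ring O, C3–C10) comes from a ten-membered thia-oxacycle by loss of SO2; then both C–S bonds, the furanone O–C3 bond, and C10–C1, C8–C9 and C7–C8.
- Forward order: γ-lactone from a chiral-pool butenolide, then chain C8–C10, then the furan-3(2H)-one, then the ten-membered cyclic sulfide and sulfone, then contraction to the nine-membered ring, then α-methylene, the two esters and O15 deprotection.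
- Enabling feature: C4=C5 lies inside the nine-membered ring next to C3 of the furanone. C4 is γ (vinylogous α) to the C1 ketone, so in the sulfone C4–H is by far the most acidic proton, and halogenation followed by 1,3-elimination and SO2 extrusion welds C4 to C5.
- Stereochemistry: C6 from (S)-5-(hydroxymethyl)butenolide; C7 by anti conjugate addition; C8 and C9 by reagent-controlled (Z)-γ-alkoxyallylboration (syn); C10 by Cram-chelate alkynylation; the Z geometry of C4=C5 is imposed by the bridged ring.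

Key step: step 14

Remark: germacrane numbering is used (C1 ketone, C2=C3, ring O between C3 and C10, C4 bearing C15, C6 lactone oxygen, C8 and C9 ester oxygens, C10 bearing C14, C11=C13, C12 lactone carbonyl), and 3-((tert-butyldiphenylsilyl)oxy)propanal is assumed purchasable (otherwise one oxidation from the commercial alcohol).

Step 1
Reactants: 1 (S)-5-(hydroxymethyl)furan-2(5H)-one
Product: 2 (S)-5-(chloromethyl)furan-2(5H)-one
Conditions: PPh3, N-chlorosuccinimide, CH2Cl2, 0 °C to rt
Reagents that add atoms: N-chlorosuccinimide, ClN1C(=O)CCC1=O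
Why: Appel-type chlorination of the primary alcohol under neutral conditions should leave the base-sensitive butenolide and the C6 stereocentre untouched and installs the leaving group for the later C5–S bond.

Step 2
Reactants: 2 (S)-5-(chloromethyl)furan-2(5H)-one
Product: 3 (4R,5S)-5-(chloromethyl)-4-vinyldihydrofuran-2(3H)-one
Conditions: CH2=CHMgBr, CuI (10 mol %), Me3SiCl, THF, −78 °C; aq. NH4Cl
Reagents that add atoms: vinylmagnesium bromide, C=C[Mg]Br
Why: Copper-catalysed conjugate addition to a γ-substituted butenolide should occur anti to the chloromethyl group, setting C7 in the 6,7-trans relationship of the target.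

Step 3
Reactants: 3 (4R,5S)-5-(chloromethyl)-4-vinyldihydrofuran-2(3H)-one
Product: 4 (2S,3S)-2-(chloromethyl)-5-oxotetrahydrofuran-3-carbaldehyde
Conditions: O3, CH2Cl2, −78 °C; then PPh3, −78 °C to rt
Reagents that add atoms: ozone, [O-][O+]=O
Why: Ozonolysis with reductive work-up cleaves the only alkene to the C8 aldehyde under neutral conditions, which matters because this β-acyloxy aldehyde would eliminate or epimerise with base.

Step 4
Reactants: 4 (2S,3S)-2-(chloromethyl)-5-oxotetrahydrofuran-3-carbaldehyde; 5 3-(methoxymethoxy)prop-1-ene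
Product: 7 (4R,5S)-5-(chloromethyl)-4-[(1S,2S)-1-hydroxy-2-(methoxymethoxy)but-3-en-1-yl]dihydrofuran-2(3H)-one, via Brown alkoxyallylborane 6 (not isolated)
Conditions: 5, sBuLi, THF, −78 °C; (+)-Ipc2BOMe; BF3·OEt2; then 4, −78 °C; 30% H2O2, pH 7 phosphate buffer, 0 °C to rt
Reagents that add atoms: none
Why: Brown (Z)-γ-alkoxyallylboration through a chair transition state should give the 8,9-syn diol monoether, the isopinocampheyl groups from (−)-α-pinene directing the allyl unit to the Re face of the aldehyde, so that C8 and C9 arise under reagent control with O8 free and O9 protected.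

Step 5
Reactants: 7 the homoallylic alcohol of step 4
Product: 8 O8-tert-butyldimethylsilyl ether of 7
Conditions: tBuMe2SiOTf, 2,6-lutidine, CH2Cl2, −78 to 0 °C
Reagents that add atoms: tert-butyldimethylsilyl triflate, CC(C)(C)[Si](C)(C)OS(=O)(=O)C(F)(F)F
Why: Silylation of the C8 hydroxyl prevents translactonisation to the 8,12-olide and gives a non-chelating group, so the C9 MOM ether is the only chelating oxygen in step 8.

Step 6
Reactants: 8 O8-tert-butyldimethylsilyl ether of 7
Product: 9 C10 methyl ketone (5-(chloromethyl)-4-[1-(tert-butyldimethylsilyloxy)-2-(methoxymethoxy)-3-oxobutyl]dihydrofuran-2(3H)-one with C6–C9 as in the target)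
Conditions: PdCl2 (10 mol %), CuCl (20 mol %), O2 (1 atm), DMF/H2O 7:1, rt
Reagents that add atoms: water, O
Why: Tsuji–Wacker oxidation of the terminal alkene should give the methyl ketone by Markovnikov hydroxypalladation and β-hydride elimination, making C10 the carbonyl and the former terminal carbon C14.

Step 7
Reactants: 10 3-((tert-butyldiphenylsilyl)oxy)propanal
Product: 11 5-((tert-butyldiphenylsilyl)oxy)pent-1-yn-3-ol (racemic)
Conditions: HC≡CMgBr, THF, 0 °C; aq. NH4Cl
Reagents that add atoms: ethynylmagnesium bromide, C#C[Mg]Br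
Why: 1,2-Addition of the alkynyl Grignard reagent gives the propargylic alcohol carrying C1–C4 and C15, whose carbinol centre may be racemic because it is oxidised in step 9.

Step 8
Reactants: 9 C10 methyl ketone; 11 5-((tert-butyldiphenylsilyl)oxy)pent-1-yn-3-ol
Product: 13 propargylic diol (C10 tertiary alcohol joined to C1≡C2–C3H(OH)–C4H2–C15H2OTBDPS; epimers at C3), via dimagnesium alkynide 12 (not isolated)
Conditions: 11, EtMgBr (2.1 equiv), THF, 0 °C to rt; then 9, CH2Cl2, −78 to −20 °C; aq. NH4Cl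
Reagents that add atoms: none
Why: Cram-chelate addition, in which magnesium bridges the C10 carbonyl and the C9 MOM oxygen and the alkynyl group attacks from the face opposite C8, should give the 9,10-syn tertiary alcohol with C10 as in the target.

Step 9
Reactants: 13 propargylic diol
Product: 14 γ-hydroxy ynone (C3 ketone, free C10 tertiary alcohol)
Conditions: Dess–Martin periodinane, NaHCO3, CH2Cl2, 0 °C to rt
Reagents that add atoms: none
Why: Dess–Martin oxidation can only touch the secondary propargylic alcohol at C3, since the C10 alcohol is tertiary.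

Step 10
Reactants: 14 γ-hydroxy ynone
Product: 15 furan-3(2H)-one (2-methyl-2-alkyl-5-(2-silyloxyethyl), with O bridging C10 and C3)
Conditions: (4-CF3C6H4)3PAuCl (5 mol %), AgOTf (5 mol %), wet toluene, rt
Reagents that add atoms: none
Why: Gold-catalysed cycloisomerisation of a γ-hydroxy ynone (hydration of the activated alkyne at C1, 5-exo attack of the C10 hydroxyl on the C3 carbonyl, loss of water) should close the furanone without touching the C10 stereocentre.

Step 11
Reactants: 15 furan-3(2H)-one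
Product: 17 C4 bromide of 15 (epimers at C4), via silyl dienol ether 16 (not isolated)
Conditions: Me3SiOTf, Et3N, CH2Cl2, −78 to 0 °C; then N-bromosuccinimide, THF, −78 °C
Reagents that add atoms: N-bromosuccinimide, BrN1C(=O)CCC1=O
Why: Soft enolisation removes the γ-proton at C4 of the vinylogous ester and the resulting 2-silyloxydiene should be brominated at its γ-terminus, as in γ-bromination of enones through dienol silyl ethers; the C4 configuration is irrelevant.

Step 12
Reactants: 17 C4 bromide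
Product: 19 ten-membered cyclic sulfide (C4–S–C5 bridge), via C4 thiolate 18 (not isolated)
Conditions: Na2S·9H2O (1.05 equiv), nBu4NI (0.2 equiv), DMF, slow addition of 17 (final 2 mM), rt to 45 °C
Reagents that add atoms: sodium sulfide, [Na+].[Na+].[S-2]
Why: Twofold SN2 thioetherification, in which sulfide first displaces the activated C4 bromide and the thiolate then closes the ten-membered ring at the primary C5 chloride under high dilution with iodide catalysis, is the standard entry to cyclic sulfides for Ramberg–Bäcklund contraction.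

Step 13
Reactants: 19 ten-membered cyclic sulfide
Product: 20 ten-membered cyclic sulfone
Conditions: mCPBA (2.2 equiv), NaHCO3, CH2Cl2, 0 °C to rt
Reagents that add atoms: 3-chloroperbenzoic acid, OOC(=O)c1cccc(Cl)c1
Why: Peracid oxidation of a dialkyl sulfide to the sulfone is fast, whereas the electron-poor furanone alkene should not be epoxidised.

Step 14
Reactants: 20 ten-membered cyclic sulfone
Product: 24 nine-membered furanone lactone (Z C4=C5; O8 TBS, O9 MOM, O15 TBDPS; C11 H2), via chloro sulfone carboxylate 21 (not isolated), via episulfone 22 (not isolated), via hydroxy carboxylate 23 (not isolated)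
Conditions: KOH (powdered), CCl4, tBuOH/H2O 10:1, 0 °C to rt; then 1 M HCl, THF, rt
Reagents that add atoms: none
Why: Hydroxide first opens the γ-lactone to the potassium 4-hydroxy carboxylate; C4–H (α to the sulfonyl group and γ to the C1 ketone) is then removed and chlorinated by halogen transfer from CCl4, the C5 carbanion displaces chloride in a 3-exo-tet closure to the episulfone, and cheletropic loss of SO2 forms C4=C5 and contracts the ten-membered thia-oxacycle to the nine-membered oxacycle. The closest known reaction type is the Meyers one-flask Ramberg–Bäcklund contraction of medium and large cyclic sulfones to cycloalkenes. Acidification re-forms the γ-lactone by 5-exo-trig acyl substitution of the C6 hydroxyl on the C12 acid. No stereocentre is created; the Z geometry of C4=C5 is imposed by the bridged nine-membered ring, which can only hold the cis-fused episulfone and the cis alkene, and C6–C10 are untouched. The step needs halogenation at C4 and not C5, which the much higher acidity of C4–H should secure, and 1,3-elimination instead of β-elimination from the C5 carbanion, which the open alkoxide form of the lactone and ether protection of O8, O9 and O15 should secure.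

Step 15
Reactants: 24 nine-membered furanone lactone
Product: 27 α-methylene lactone (C11=C13), via Mannich base 25 (not isolated), via ammonium iodide 26 (not isolated)
Conditions: LiN(iPr)2, THF, −78 °C; Me2N=CH2 I, −78 °C to rt; MeI, CH2Cl2/MeOH, rt; aq. NaHCO3, rt
Reagents that add atoms: Eschenmoser's salt, C=[N+](C)C.[I-]
Why: Kinetic lactone enolate aminomethylation followed by quaternisation and E1cB loss of trimethylamine is the standard α-methylenation of γ-butyrolactones, C11 being the only CH2 flanking a carbonyl.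

Step 16
Reactants: 27 α-methylene lactone
Product: 28 C9 alcohol
Conditions: Me2BBr, CH2Cl2, −78 °C; then aq. NaHCO3/THF
Reagents that add atoms: none
Why: Bromodimethylborane cleaves the acetal-type MOM ether at low temperature and should leave silyl ethers, the lactone and the enones alone.

Step 17
Reactants: 28 C9 alcohol
Product: 29 C9 isovalerate
Conditions: isovaleryl chloride, pyridine, DMAP (cat.), CH2Cl2, 0 °C to rt
Reagents that add atoms: isovaleryl chloride, CC(C)CC(Cl)=O
Why: DMAP-catalysed acylation of the hindered secondary C9 alcohol is unambiguous while O8 and O15 are silylated.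

Step 18
Reactants: 29 C9 isovalerate
Product: 30 C8 alcohol
Conditions: HF·pyridine, pyridine/THF, 0 °C
Reagents that add atoms: none
Why: Under acidic fluoride the secondary tert-butyldimethylsilyl ether should be cleaved much faster than the primary tert-butyldiphenylsilyl ether, and esters, lactone and enones are inert.

Step 19
Reactants: 30 C8 alcohol
Product: 31 O15-tert-butyldiphenylsilyl ether of the target
Conditions: methacryloyl chloride, Et3N, DMAP (cat.), CH2Cl2, −20 to 0 °C
Reagents that add atoms: methacryloyl chloride, CC(=C)C(Cl)=O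
Why: Acylation of the C8 alcohol with a reactive acid chloride at low temperature should outrun 1,2-acyl migration from O9.

Step 20
Reactants: 31 O15-tert-butyldiphenylsilyl ether of the target
Product: 32 CNP0552093.1
Conditions: nBu4NF/AcOH 1:1, THF, 0 °C to rt
Reagents that add atoms: none
Why: Acetic-acid-buffered fluoride removes the primary allylic silyl ether and should not add to the Michael acceptors or cleave the esters.

**Compound list**
1 | (S)-5-(hydroxymethyl)furan-2(5H)-one | O=C1C=C[C@@H](CO)O1 | starting material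
2 | (S)-5-(chloromethyl)furan-2(5H)-one | O=C1C=C[C@@H](CCl)O1 | intermediate
3 | (4R,5S)-5-(chloromethyl)-4-vinyldihydrofuran-2(3H)-one | ClC[C@H]1OC(=O)C[C@@H]1C=C | intermediate
4 | (2S,3S)-2-(chloromethyl)-5-oxotetrahydrofuran-3-carbaldehyde | ClC[C@H]1OC(=O)C[C@@H]1C=O | intermediate
5 | 3-(methoxymethoxy)prop-1-ene (allyl MOM ether) | C=CCOCOC | starting material
6 | [(Z)-3-(methoxymethoxy)allyl]diisopinocampheylborane (Ipc groups from (−)-α-pinene) | COCO/C=C\CB([C@H]1C[C@H]2C[C@@H]([C@@H]1C)C2(C)C)[C@H]1C[C@H]2C[C@@H]([C@@H]1C)C2(C)C | intermediate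
7 | (4R,5S)-5-(chloromethyl)-4-[(1S,2S)-1-hydroxy-2-(methoxymethoxy)but-3-en-1-yl]dihydrofuran-2(3H)-one | ClC[C@H]1OC(=O)C[C@@H]1[C@H](O)[C@@H](OCOC)C=C | intermediate
8 | O8-tert-butyldimethylsilyl ether of 7 | ClC[C@H]1OC(=O)C[C@@H]1[C@H](O[Si](C)(C)C(C)(C)C)[C@@H](OCOC)C=C | intermediate
9 | C10 methyl ketone (C5–C12 and C14; O8 TBS, O9 MOM) | ClC[C@H]1OC(=O)C[C@@H]1[C@H](O[Si](C)(C)C(C)(C)C)[C@@H](OCOC)C(C)=O | intermediate
10 | 3-((tert-butyldiphenylsilyl)oxy)propanal | O=CCCO[Si](c1ccccc1)(c1ccccc1)C(C)(C)C | starting material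
11 | 5-((tert-butyldiphenylsilyl)oxy)pent-1-yn-3-ol (racemic) | C#CC(O)CCO[Si](c1ccccc1)(c1ccccc1)C(C)(C)C | intermediate
12 | bis(bromomagnesium) alkynide/alkoxide of 11 | Br[Mg]C#CC(O[Mg]Br)CCO[Si](c1ccccc1)(c1ccccc1)C(C)(C)C | intermediate
13 | propargylic diol (C10 tertiary alcohol; C3 epimers) | ClC[C@H]1OC(=O)C[C@@H]1[C@H](O[Si](C)(C)C(C)(C)C)[C@@H](OCOC)[C@](C)(O)C#CC(O)CCO[Si](c1ccccc1)(c1ccccc1)C(C)(C)C | intermediate
14 | γ-hydroxy ynone | ClC[C@H]1OC(=O)C[C@@H]1[C@H](O[Si](C)(C)C(C)(C)C)[C@@H](OCOC)[C@](C)(O)C#CC(=O)CCO[Si](c1ccccc1)(c1ccccc1)C(C)(C)C | intermediate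
15 | furan-3(2H)-one (acyclic at C4/C5; C5 chloride) | ClC[C@H]1OC(=O)C[C@@H]1[C@H](O[Si](C)(C)C(C)(C)C)[C@@H](OCOC)[C@]2(C)OC(CCO[Si](c3ccccc3)(c3ccccc3)C(C)(C)C)=CC2=O | intermediate
16 | trimethylsilyl dienol ether of 15 (C3=C4, C1–OSiMe3) | ClC[C@H]1OC(=O)C[C@@H]1[C@H](O[Si](C)(C)C(C)(C)C)[C@@H](OCOC)[C@]2(C)OC(=CCO[Si](c3ccccc3)(c3ccccc3)C(C)(C)C)C=C2O[Si](C)(C)C | intermediate
17 | C4 bromide of 15 (C4 epimers) | ClC[C@H]1OC(=O)C[C@@H]1[C@H](O[Si](C)(C)C(C)(C)C)[C@@H](OCOC)[C@]2(C)OC(C(Br)CO[Si](c3ccccc3)(c3ccccc3)C(C)(C)C)=CC2=O | intermediate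
18 | sodium C4 thiolate (C5 chloride still in place) | ClC[C@H]1OC(=O)C[C@@H]1[C@H](O[Si](C)(C)C(C)(C)C)[C@@H](OCOC)[C@]2(C)OC(C([S-])CO[Si](c3ccccc3)(c3ccccc3)C(C)(C)C)=CC2=O.[Na+] | intermediate
19 | ten-membered cyclic sulfide (ring O, C3, C4, S, C5–C10) | C1[C@H]2OC(=O)C[C@@H]2[C@H](O[Si](C)(C)C(C)(C)C)[C@@H](OCOC)[C@]3(C)OC(C(S1)CO[Si](c4ccccc4)(c4ccccc4)C(C)(C)C)=CC3=O | intermediate
20 | ten-membered cyclic sulfone | O=S1(=O)C[C@H]2OC(=O)C[C@@H]2[C@H](O[Si](C)(C)C(C)(C)C)[C@@H](OCOC)[C@]3(C)OC(C1CO[Si](c4ccccc4)(c4ccccc4)C(C)(C)C)=CC3=O | intermediate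
21 | potassium seco-carboxylate of the C4-chloro sulfone (lactone opened, C6–OH) | C1[C@@H](O)[C@H](CC(=O)[O-])[C@H](O[Si](C)(C)C(C)(C)C)[C@@H](OCOC)[C@]2(C)OC(C(Cl)(CO[Si](c3ccccc3)(c3ccccc3)C(C)(C)C)S1(=O)=O)=CC2=O.[K+] | intermediate
22 | episulfone (thiirane 1,1-dioxide across C4–C5), potassium carboxylate | O=S1(=O)C2[C@@H](O)[C@H](CC(=O)[O-])[C@H](O[Si](C)(C)C(C)(C)C)[C@@H](OCOC)[C@]3(C)OC(C12CO[Si](c4ccccc4)(c4ccccc4)C(C)(C)C)=CC3=O.[K+] | intermediate
23 | potassium 6-hydroxy carboxylate of the ring-contracted diene (Z C4=C5) | CC(C)(C)[Si](C)(C)O[C@H]1[C@@H](CC(=O)[O-])[C@H](O)/C=C(/CO[Si](c3ccccc3)(c3ccccc3)C(C)(C)C)C2=CC(=O)[C@@](C)(O2)[C@@H]1OCOC.[K+] | intermediate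
24 | nine-membered furanone lactone (O8 TBS, O9 MOM, O15 TBDPS, C11 H2) | CC(C)(C)[Si](C)(C)O[C@H]1[C@H]2CC(=O)O[C@@H]2/C=C(/CO[Si](c3ccccc3)(c3ccccc3)C(C)(C)C)C2=CC(=O)[C@@](C)(O2)[C@@H]1OCOC | intermediate
25 | C11 dimethylaminomethyl lactone (Mannich base, C11 epimers) | CC(C)(C)[Si](C)(C)O[C@H]1[C@H]2C(CN(C)C)C(=O)O[C@@H]2/C=C(/CO[Si](c3ccccc3)(c3ccccc3)C(C)(C)C)C2=CC(=O)[C@@](C)(O2)[C@@H]1OCOC | intermediate
26 | C11 trimethylammoniomethyl lactone iodide | CC(C)(C)[Si](C)(C)O[C@H]1[C@H]2C(C[N+](C)(C)C)C(=O)O[C@@H]2/C=C(/CO[Si](c3ccccc3)(c3ccccc3)C(C)(C)C)C2=CC(=O)[C@@](C)(O2)[C@@H]1OCOC.[I-] | intermediate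
27 | α-methylene lactone (O8 TBS, O9 MOM, O15 TBDPS) | CC(C)(C)[Si](C)(C)O[C@H]1[C@H]2C(=C)C(=O)O[C@@H]2/C=C(/CO[Si](c3ccccc3)(c3ccccc3)C(C)(C)C)C2=CC(=O)[C@@](C)(O2)[C@@H]1OCOC | intermediate
28 | C9 alcohol (O8 TBS, O15 TBDPS) | CC(C)(C)[Si](C)(C)O[C@H]1[C@H]2C(=C)C(=O)O[C@@H]2/C=C(/CO[Si](c3ccccc3)(c3ccccc3)C(C)(C)C)C2=CC(=O)[C@@](C)(O2)[C@@H]1O | intermediate
29 | C9 isovalerate (O8 TBS, O15 TBDPS) | CC(C)(C)[Si](C)(C)O[C@H]1[C@H]2C(=C)C(=O)O[C@@H]2/C=C(/CO[Si](c3ccccc3)(c3ccccc3)C(C)(C)C)C2=CC(=O)[C@@](C)(O2)[C@@H]1OC(=O)CC(C)C | intermediate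
30 | C8 alcohol (C9 isovalerate, O15 TBDPS) | O[C@H]1[C@H]2C(=C)C(=O)O[C@@H]2/C=C(/CO[Si](c3ccccc3)(c3ccccc3)C(C)(C)C)C2=CC(=O)[C@@](C)(O2)[C@@H]1OC(=O)CC(C)C | intermediate
31 | O15-tert-butyldiphenylsilyl ether of the target | C=C(C)C(=O)O[C@H]1[C@H]2C(=C)C(=O)O[C@@H]2/C=C(/CO[Si](c3ccccc3)(c3ccccc3)C(C)(C)C)C2=CC(=O)[C@@](C)(O2)[C@@H]1OC(=O)CC(C)C | intermediate
32 | CNP0552093.1 (6R,7S,8S,9R,10S; 4Z) | C=C(C)C(=O)O[C@H]1[C@H]2C(=C)C(=O)O[C@@H]2/C=C(/CO)C2=CC(=O)[C@@](C)(O2)[C@@H]1OC(=O)CC(C)C | target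

Total step count: 20. Longest linear sequence: 19 steps (steps 1–6 and 8–20, from 1); step 7 is a one-step branch.

**Steps most likely to fail**

Step 14. Halogen transfer from CCl4 may be followed by dichlorocarbene capture or over-chlorination, hydroxide may attack the vinylogous ester, and the β-oxido sulfone may undergo retro-aldol cleavage before the 1,3-elimination. The fallback sets out from sulfide 19 and separates halogenation from the base step. N-Chlorosuccinimide in CH2Cl2 should chlorinate the sulfide at its more acidic α-carbon to give the C4 chloro sulfide F1. Oxidation with mCPBA then gives the C4 chloro sulfone F2. F2 is treated with aqueous KOH in THF at 0 °C without any halogen source (classical Ramberg–Bäcklund reaction), which comes back to the route at 21 and, after acidification, at 24.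

Step 12. Ring closure at the unactivated primary chloride may be slow, so that intermolecular thioether formation (oligomerisation) and loss of HBr from the C4 bromide compete. The fallback sets out from furanone 15 and reverses the order of C–S bond formation, so that the ring closes at the activated centre. KSAc and NaI in DMF should convert the chloride into the C5 thioacetate F3. Soft enolisation (Me3SiOTf, Et3N) gives the silyl dienol ether F4, and N-bromosuccinimide gives the C4 bromo thioacetate F5. Hydrazine acetate in DMF at high dilution frees the C5 thiol F6, which with iPr2NEt closes onto the C4 bromide and comes back to the route at 19.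

Step 15. The amide base may abstract the doubly vinylogous proton at C6 of the dienyl furanone instead of enolising C11, leading to epimerisation or decomposition. The fallback sets out from 24 and avoids amide bases. Methyl magnesium carbonate (MeOMgOCO2Me) in DMF with heating, then dilute HCl, should carboxylate the lactone through its magnesium chelate to give the C11 carboxylic acid F7. Aqueous formaldehyde and diethylamine in AcOH/NaOAc then give the aminomethyl acid F8, which loses CO2 and diethylamine and comes back to the route at 27.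

**Further compounds**
F1 | step 14 | C4 chloro sulfide of 19 (C4 epimers) | C1[C@H]2OC(=O)C[C@@H]2[C@H](O[Si](C)(C)C(C)(C)C)[C@@H](OCOC)[C@]3(C)OC(C(Cl)(CO[Si](c4ccccc4)(c4ccccc4)C(C)(C)C)S1)=CC3=O
F2 | step 14 | C4 chloro sulfone | C1[C@H]2OC(=O)C[C@@H]2[C@H](O[Si](C)(C)C(C)(C)C)[C@@H](OCOC)[C@]3(C)OC(C(Cl)(CO[Si](c4ccccc4)(c4ccccc4)C(C)(C)C)S1(=O)=O)=CC3=O
F3 | step 12 | C5 thioacetate of 15 | CC(=O)SC[C@H]1OC(=O)C[C@@H]1[C@H](O[Si](C)(C)C(C)(C)C)[C@@H](OCOC)[C@]2(C)OC(CCO[Si](c3ccccc3)(c3ccccc3)C(C)(C)C)=CC2=O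
F4 | step 12 | trimethylsilyl dienol ether of F3 | CC(=O)SC[C@H]1OC(=O)C[C@@H]1[C@H](O[Si](C)(C)C(C)(C)C)[C@@H](OCOC)[C@]2(C)OC(=CCO[Si](c3ccccc3)(c3ccccc3)C(C)(C)C)C=C2O[Si](C)(C)C
F5 | step 12 | C4 bromo C5 thioacetate (C4 epimers) | CC(=O)SC[C@H]1OC(=O)C[C@@H]1[C@H](O[Si](C)(C)C(C)(C)C)[C@@H](OCOC)[C@]2(C)OC(C(Br)CO[Si](c3ccccc3)(c3ccccc3)C(C)(C)C)=CC2=O
F6 | step 12 | C4 bromo C5 thiol | SC[C@H]1OC(=O)C[C@@H]1[C@H](O[Si](C)(C)C(C)(C)C)[C@@H](OCOC)[C@]2(C)OC(C(Br)CO[Si](c3ccccc3)(c3ccccc3)C(C)(C)C)=CC2=O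
F7 | step 15 | C11 carboxylic acid of 24 (C11 epimers) | CC(C)(C)[Si](C)(C)O[C@H]1[C@H]2C(C(=O)O)C(=O)O[C@@H]2/C=C(/CO[Si](c3ccccc3)(c3ccccc3)C(C)(C)C)C2=CC(=O)[C@@](C)(O2)[C@@H]1OCOC
F8 | step 15 | C11 diethylaminomethyl C11 carboxylic acid | CC(C)(C)[Si](C)(C)O[C@H]1[C@H]2C(CN(CC)CC)(C(=O)O)C(=O)O[C@@H]2/C=C(/CO[Si](c3ccccc3)(c3ccccc3)C(C)(C)C)C2=CC(=O)[C@@](C)(O2)[C@@H]1OCOC
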